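**Plan**

- Numbering: the chain runs C1 (CH2 on furan ring A), C2 (acetoxy carbon), C3=C4(Me), C5, C6=C7, C8(Me)=C9, C10, C11 (CH2 on furan ring B); ring atoms are O1 and C2–C5 of each furan.
- Enabling feature: C1 and C11 each end in the same 3-monosubstituted furan, and each furan maps onto a 2-(alkoxymethyl)allyl group, CH2=C(chain)–CH2–O–, so rings A and B can both come from one acyclic precursor with two such termini.
- Retrosynthesis: both furans are taken back to 2-methoxy-2,5-dihydrofurans, then the ring C3=C4 bond of ring A and of ring B is cut (ring-closing metathesis). Next come the two acetal C–O bonds, then C1–C2 (allylation of a C2 aldehyde), C5–C6 (allyl–alkenyl coupling), C6=C7 and C8=C9 (olefinations), and C10–C11 (Claisen).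
- Forward: monosilylated 2-methylenepropane-1,3-diol is used twice. One copy is grown from the C11 end to the C2 aldehyde, and the other adds as an allylstannane to bring C1 and the ring A terminus. Acetylation, desilylation and double acetal formation follow; rings A and B then close together and are aromatised last.
- Stereochemistry: C2 (S) comes from a catalyst-controlled Keck allylation; 8E from a stabilised-ylide Wittig reaction, 6E from a Takai–Utimoto olefination, 3E carried over from the E bromoenoate.

Key step: step 14

Assumption: the acetal carbons of 21 and 22 are formed without control, so both are carried as mixtures of acetal epimers; this is harmless because these carbons become sp2 in step 15.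

**Route**

Step 1
Reactants: 1 2-methylenepropane-1,3-diol
Product: 2 2-({[tert-butyl(dimethyl)silyl]oxy}methyl)prop-2-en-1-ol
Conditions: NaH (1.0 equiv), THF, 0 °C → rt; then TBSCl (1.0 equiv), rt
Reagents that add atoms: tert-butyl(chloro)dimethylsilane (TBSCl), CC(C)(C)[Si](C)(C)Cl
Why: Williamson-type O-silylation of the monosodium alkoxide, whose poor solubility in THF limits deprotonation to one hydroxyl of the symmetric diol, should give mainly the monoether.

Step 2
Reactants: 2 2-({[tert-butyl(dimethyl)silyl]oxy}methyl)prop-2-en-1-ol; 3 triethyl orthoacetate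
Product: 5 ethyl 4-({[tert-butyl(dimethyl)silyl]oxy}methyl)pent-4-enoate, via allyl ketene acetal 4 (not isolated)
Conditions: MeC(OEt)3 (6 equiv), EtCO2H (cat.), 140 °C, EtOH distilled off
Reagents that add atoms: none
Why: Johnson–Claisen rearrangement: acid-catalysed exchange with the orthoester gives allyl ketene acetal 4, whose [3,3]-sigmatropic shift forms the C10–C11 bond and turns the former carbinol carbon into the exocyclic methylene, while the silyl ether is inert to the weak acid.

Step 3
Reactants: 5 ethyl 4-({[tert-butyl(dimethyl)silyl]oxy}methyl)pent-4-enoate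
Product: 6 4-({[tert-butyl(dimethyl)silyl]oxy}methyl)pent-4-enal
Conditions: i-Bu2AlH (1.1 equiv), CH2Cl2, −78 °C; MeOH, then aq. potassium sodium tartrate
Reagents that add atoms: none
Why: Partial reduction of an ester with i-Bu2AlH: at −78 °C the tetrahedral aluminium hemiacetal persists until work-up, so the unhindered aliphatic ester should stop at the aldehyde.

Step 4
Reactants: 6 4-({[tert-butyl(dimethyl)silyl]oxy}methyl)pent-4-enal; 7 2-(triphenyl-λ5-phosphanylidene)propanal
Product: 8 (2E)-6-({[tert-butyl(dimethyl)silyl]oxy}methyl)-2-methylhepta-2,6-dienal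
Conditions: toluene, 90 °C
Reagents that add atoms: none
Why: Wittig olefination with a stabilised, α-methyl-substituted formyl ylide forms C8=C9 reversibly enough that the E trisubstituted enal, with the chain trans to the formyl group, should predominate, and the aliphatic aldehyde reacts faster than the hindered enal product.

Step 5
Reactants: 8 (2E)-6-({[tert-butyl(dimethyl)silyl]oxy}methyl)-2-methylhepta-2,6-dienal; 9 2-(dichloromethyl)-4,4,5,5-tetramethyl-1,3,2-dioxaborolane
Product: 10 2-[(1E,3E)-7-({[tert-butyl(dimethyl)silyl]oxy}methyl)-3-methylocta-1,3,7-trien-1-yl]-4,4,5,5-tetramethyl-1,3,2-dioxaborolane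
Conditions: CrCl2 (8 equiv), LiI (4 equiv), THF, rt
Reagents that add atoms: none
Why: Takai–Utimoto boryl-olefination: LiI exchanges one chloride of 9 for iodide, divalent chromium reduces it to a geminal dichromium species that adds to the aldehyde and eliminates anti, forming C6=C7 with E geometry without touching the silyl ether or the other alkenes.

Step 6
Reactants: 10 2-[(1E,3E)-7-({[tert-butyl(dimethyl)silyl]oxy}methyl)-3-methylocta-1,3,7-trien-1-yl]-4,4,5,5-tetramethyl-1,3,2-dioxaborolane; 11 ethyl (2E)-4-bromo-3-methylbut-2-enoate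
Product: 12 ethyl (2E,5E,7E)-11-({[tert-butyl(dimethyl)silyl]oxy}methyl)-3,7-dimethyldodeca-2,5,7,11-tetraenoate
Conditions: Pd(PPh3)4 (5 mol %), K3PO4 (3 equiv), THF–H2O, 40 °C, degassed
Reagents that add atoms: none
Why: Suzuki–Miyaura allyl–alkenyl coupling: zerovalent palladium inserts into the allylic C–Br bond, the phosphate-activated alkenylboronate transmetalates with retention, and reductive elimination at the unsubstituted allyl terminus forms C5–C6 while keeping the enoate conjugated and E, the mild base and low temperature guarding the skipped diene against migration.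

Step 7
Reactants: 12 ethyl (2E,5E,7E)-11-({[tert-butyl(dimethyl)silyl]oxy}methyl)-3,7-dimethyldodeca-2,5,7,11-tetraenoate
Product: 13 (2E,5E,7E)-11-({[tert-butyl(dimethyl)silyl]oxy}methyl)-3,7-dimethyldodeca-2,5,7,11-tetraen-1-ol
Conditions: i-Bu2AlH (2.5 equiv), CH2Cl2, −78 °C; aq. potassium sodium tartrate
Reagents that add atoms: none
Why: 1,2-Reduction of the conjugated ester by excess i-Bu2AlH at −78 °C gives the allylic alcohol without conjugate reduction or base-mediated alkene migration.

Step 8
Reactants: 13 (2E,5E,7E)-11-({[tert-butyl(dimethyl)silyl]oxy}methyl)-3,7-dimethyldodeca-2,5,7,11-tetraen-1-ol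
Product: 14 (2E,5E,7E)-11-({[tert-butyl(dimethyl)silyl]oxy}methyl)-3,7-dimethyldodeca-2,5,7,11-tetraenal
Conditions: activated MnO2 (excess), CH2Cl2, rt; filtered and used at once
Reagents that add atoms: none
Why: Allylic oxidation with activated MnO2 is selective for the allylic alcohol, runs under neutral conditions and stops at the enal, so the 2E geometry and the doubly allylic C5 methylene should survive.

Step 9
Reactants: 2 2-({[tert-butyl(dimethyl)silyl]oxy}methyl)prop-2-en-1-ol
Product: 16 tributyl[2-({[tert-butyl(dimethyl)silyl]oxy}methyl)prop-2-en-1-yl]stannane, via allylic mesylate 15 (not isolated)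
Conditions: n-BuLi, THF, −78 °C; MsCl, −78 °C; then Bu3SnLi (from Bu3SnH, LiN(i-Pr)2, THF, 0 °C), −78 °C → rt
Reagents that add atoms: methanesulfonyl chloride, CS(=O)(=O)Cl (atoms kept only in 15); tributylstannyllithium, [Li][Sn](CCCC)(CCCC)CCCC
Why: One-pot sulfonylation and nucleophilic displacement: the lithium alkoxide is mesylated at low temperature and the stannyl anion substitutes the allylic mesylate, direct and allylic-transposed attack giving the same 2-substituted allylstannane.

Step 10
Reactants: 14 (2E,5E,7E)-11-({[tert-butyl(dimethyl)silyl]oxy}methyl)-3,7-dimethyldodeca-2,5,7,11-tetraenal; 16 tributyl[2-({[tert-butyl(dimethyl)silyl]oxy}methyl)prop-2-en-1-yl]stannane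
Product: 17 (2S,3E,6E,8E)-1,11-bis(3-{[tert-butyl(dimethyl)silyl]oxy}prop-1-en-2-yl)-4,8-dimethylundeca-3,6,8-trien-2-ol
Conditions: (S)-BINOL (20 mol %), Ti(OiPr)4 (10 mol %), 4 Å MS, CH2Cl2, −20 °C; aq. NaHCO3
Reagents that add atoms: none
Why: Keck catalytic asymmetric allylation: the chiral Lewis acid formed from (S)-BINOL and Ti(OiPr)4 activates the aldehyde and directs the 2-substituted allylstannane, in an open transition state, to the Si face of the carbonyl group, which forms C1–C2 and sets C2 as S in the sense established for this catalyst with allyl- and 2-substituted allylstannanes.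

Step 11
Reactants: 17 (2S,3E,6E,8E)-1,11-bis(3-{[tert-butyl(dimethyl)silyl]oxy}prop-1-en-2-yl)-4,8-dimethylundeca-3,6,8-trien-2-ol
Product: 18 (2S,3E,6E,8E)-1,11-bis(3-{[tert-butyl(dimethyl)silyl]oxy}prop-1-en-2-yl)-4,8-dimethylundeca-3,6,8-trien-2-yl acetate
Conditions: Ac2O, pyridine, DMAP (cat.), CH2Cl2, 0 °C → rt
Reagents that add atoms: acetic anhydride, CC(=O)OC(C)=O
Why: DMAP-catalysed acylation of the secondary allylic alcohol with acetic anhydride proceeds at oxygen with retention at C2.

Step 12
Reactants: 18 (2S,3E,6E,8E)-1,11-bis(3-{[tert-butyl(dimethyl)silyl]oxy}prop-1-en-2-yl)-4,8-dimethylundeca-3,6,8-trien-2-yl acetate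
Product: 19 (2S,3E,6E,8E)-1,11-bis(3-hydroxyprop-1-en-2-yl)-4,8-dimethylundeca-3,6,8-trien-2-yl acetate
Conditions: HF·pyridine, pyridine, THF, 0 °C → rt
Reagents that add atoms: none
Why: Fluoride-driven cleavage of the two primary silyl ethers with pyridine-buffered HF forms strong Si–F bonds under nearly neutral conditions in which the allylic acetate neither hydrolyses nor migrates.

Step 13
Reactants: 19 (2S,3E,6E,8E)-1,11-bis(3-hydroxyprop-1-en-2-yl)-4,8-dimethylundeca-3,6,8-trien-2-yl acetate; 20 methoxyallene
Product: 21 (2S,3E,6E,8E)-4,8-dimethyl-1,11-bis{3-[(1-methoxyprop-2-en-1-yl)oxy]prop-1-en-2-yl}undeca-3,6,8-trien-2-yl acetate (mixture of acetal epimers)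
Conditions: 20 (6 equiv), Pd(OAc)2 (10 mol %), dppp (15 mol %), Et3N, MeCN, rt
Reagents that add atoms: none
Why: Palladium-catalysed hydroalkoxylation of an alkoxyallene: a hydridopalladium species adds to methoxyallene to give a 1-methoxy-π-allyl complex that each primary allylic alcohol attacks at the oxygen-bearing carbon, giving the mixed acrolein acetals under basic conditions, while the excess allene occupies the zerovalent palladium and the C2 acetate, flanked by a trisubstituted alkene, ionises only slowly at room temperature.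

Step 14
Reactants: 21 (2S,3E,6E,8E)-4,8-dimethyl-1,11-bis{3-[(1-methoxyprop-2-en-1-yl)oxy]prop-1-en-2-yl}undeca-3,6,8-trien-2-yl acetate (mixture of acetal epimers)
Product: 22 (2S,3E,6E,8E)-1,11-bis(5-methoxy-2,5-dihydrofuran-3-yl)-4,8-dimethylundeca-3,6,8-trien-2-yl acetate (mixture of acetal epimers)
Conditions: second-generation Grubbs catalyst RuCl2(=CHPh)(H2IMes)(PCy3) (10 mol %), CH2Cl2 (0.005 M), 40 °C, argon sweep
Reagents that add atoms: none
Why: The benzylidene of the catalyst exchanges onto each monosubstituted acetal vinyl group, the new ruthenium alkylidene adds across the neighbouring 1,1-disubstituted alkene to a ruthenacyclobutane, and cycloreversion expels ethene while forming the ring C3=C4 double bond. The closest known reaction is the ring-closing metathesis of allyl acrolein mixed acetals to 2-methoxy-2,5-dihydrofurans, applied here at both chain termini of one substrate. Ring A and ring B each close as a five-membered ring by alkene metathesis at carbon (ring atoms O1, CH2, C3, C4 and the acetal carbon), with no C–O bond formed in this step. No stereocentre is created: C2 of the chain is not touched and the acetal carbons remain epimer mixtures that disappear on aromatisation. The step needs site selectivity among seven alkenes, and the substrate secures it because the catalyst loads only on the two unhindered vinyl groups and five-membered closure onto the adjacent methylene groups is far faster than attack on the trisubstituted C3=C4 and C8=C9 bonds or the flanked, conjugated C6=C7 bond of the chain, which would require rings of eight or more members or an intermolecular event that high dilution disfavours.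

Step 15
Reactants: 22 (2S,3E,6E,8E)-1,11-bis(5-methoxy-2,5-dihydrofuran-3-yl)-4,8-dimethylundeca-3,6,8-trien-2-yl acetate (mixture of acetal epimers)
Product: 23 (2S,3E,6E,8E)-1,11-di(furan-3-yl)-4,8-dimethylundeca-3,6,8-trien-2-yl acetate
Conditions: pyridinium p-toluenesulfonate (cat.), CH2Cl2, rt
Reagents that add atoms: none
Why: Acid-catalysed aromatisation: protonation and loss of methanol from each cyclic acetal gives an oxocarbenium ion that loses a proton from the ring CH2 group, the furan resonance energy driving both eliminations under acid too weak to ionise the allylic acetate.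

**Compound list**

1 | 2-methylenepropane-1,3-diol | C=C(CO)CO | starting material
2 | 2-({[tert-butyl(dimethyl)silyl]oxy}methyl)prop-2-en-1-ol | C=C(CO)CO[Si](C)(C)C(C)(C)C | intermediate
3 | triethyl orthoacetate | CCOC(C)(OCC)OCC | starting material
4 | 1-ethoxy-1-{[2-({[tert-butyl(dimethyl)silyl]oxy}methyl)prop-2-en-1-yl]oxy}ethene (allyl ketene acetal, not isolated) | C=C(OCC)OCC(=C)CO[Si](C)(C)C(C)(C)C | intermediate
5 | ethyl 4-({[tert-butyl(dimethyl)silyl]oxy}methyl)pent-4-enoate | CCOC(=O)CCC(=C)CO[Si](C)(C)C(C)(C)C | intermediate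
6 | 4-({[tert-butyl(dimethyl)silyl]oxy}methyl)pent-4-enal | O=CCCC(=C)CO[Si](C)(C)C(C)(C)C | intermediate
7 | 2-(triphenyl-λ5-phosphanylidene)propanal | CC(C=O)=P(c1ccccc1)(c1ccccc1)c1ccccc1 | starting material
8 | (2E)-6-({[tert-butyl(dimethyl)silyl]oxy}methyl)-2-methylhepta-2,6-dienal | O=C/C(C)=C/CCC(=C)CO[Si](C)(C)C(C)(C)C | intermediate
9 | 2-(dichloromethyl)-4,4,5,5-tetramethyl-1,3,2-dioxaborolane | ClC(Cl)B1OC(C)(C)C(C)(C)O1 | starting material
10 | 2-[(1E,3E)-7-({[tert-butyl(dimethyl)silyl]oxy}methyl)-3-methylocta-1,3,7-trien-1-yl]-4,4,5,5-tetramethyl-1,3,2-dioxaborolane | CC1(C)OB(/C=C/C(C)=C/CCC(=C)CO[Si](C)(C)C(C)(C)C)OC1(C)C | intermediate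
11 | ethyl (2E)-4-bromo-3-methylbut-2-enoate | CCOC(=O)/C=C(\C)CBr | starting material
12 | ethyl (2E,5E,7E)-11-({[tert-butyl(dimethyl)silyl]oxy}methyl)-3,7-dimethyldodeca-2,5,7,11-tetraenoate | CCOC(=O)/C=C(\C)C/C=C/C(C)=C/CCC(=C)CO[Si](C)(C)C(C)(C)C | intermediate
13 | (2E,5E,7E)-11-({[tert-butyl(dimethyl)silyl]oxy}methyl)-3,7-dimethyldodeca-2,5,7,11-tetraen-1-ol | OC/C=C(\C)C/C=C/C(C)=C/CCC(=C)CO[Si](C)(C)C(C)(C)C | intermediate
14 | (2E,5E,7E)-11-({[tert-butyl(dimethyl)silyl]oxy}methyl)-3,7-dimethyldodeca-2,5,7,11-tetraenal | O=C/C=C(\C)C/C=C/C(C)=C/CCC(=C)CO[Si](C)(C)C(C)(C)C | intermediate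
15 | 2-({[tert-butyl(dimethyl)silyl]oxy}methyl)prop-2-en-1-yl methanesulfonate (not isolated) | CS(=O)(=O)OCC(=C)CO[Si](C)(C)C(C)(C)C | intermediate
16 | tributyl[2-({[tert-butyl(dimethyl)silyl]oxy}methyl)prop-2-en-1-yl]stannane | CCCC[Sn](CCCC)(CCCC)CC(=C)CO[Si](C)(C)C(C)(C)C | intermediate
17 | (2S,3E,6E,8E)-1,11-bis(3-{[tert-butyl(dimethyl)silyl]oxy}prop-1-en-2-yl)-4,8-dimethylundeca-3,6,8-trien-2-ol | O[C@H](/C=C(\C)C/C=C/C(C)=C/CCC(=C)CO[Si](C)(C)C(C)(C)C)CC(=C)CO[Si](C)(C)C(C)(C)C | intermediate
18 | (2S,3E,6E,8E)-1,11-bis(3-{[tert-butyl(dimethyl)silyl]oxy}prop-1-en-2-yl)-4,8-dimethylundeca-3,6,8-trien-2-yl acetate | CC(=O)O[C@H](/C=C(\C)C/C=C/C(C)=C/CCC(=C)CO[Si](C)(C)C(C)(C)C)CC(=C)CO[Si](C)(C)C(C)(C)C | intermediate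
19 | (2S,3E,6E,8E)-1,11-bis(3-hydroxyprop-1-en-2-yl)-4,8-dimethylundeca-3,6,8-trien-2-yl acetate | CC(=O)O[C@H](/C=C(\C)C/C=C/C(C)=C/CCC(=C)CO)CC(=C)CO | intermediate
20 | methoxyallene (1-methoxypropa-1,2-diene) | COC=C=C | starting material
21 | (2S,3E,6E,8E)-4,8-dimethyl-1,11-bis{3-[(1-methoxyprop-2-en-1-yl)oxy]prop-1-en-2-yl}undeca-3,6,8-trien-2-yl acetate (mixture of acetal epimers) | CC(=O)O[C@H](/C=C(\C)C/C=C/C(C)=C/CCC(=C)COC(OC)C=C)CC(=C)COC(OC)C=C | intermediate
22 | (2S,3E,6E,8E)-1,11-bis(5-methoxy-2,5-dihydrofuran-3-yl)-4,8-dimethylundeca-3,6,8-trien-2-yl acetate (mixture of acetal epimers) | CC(=O)O[C@H](/C=C(\C)C/C=C/C(C)=C/CCC1=CC(OC)OC1)CC1=CC(OC)OC1 | intermediate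
23 | (2S,3E,6E,8E)-1,11-di(furan-3-yl)-4,8-dimethylundeca-3,6,8-trien-2-yl acetate (CNP0230518.1) | CC(=O)O[C@H](/C=C(\C)C/C=C/C(C)=C/CCc1ccoc1)Cc1ccoc1 | target

**Count**

Total: 15 steps. Longest linear sequence: 14 steps (steps 1–8 and 10–15, from 1); step 9 is the two-step side branch from 2.

**Steps most likely to fail**

Step 13. The zerovalent palladium formed from the catalyst system may ionise the C2 allylic acetate, with elimination to a tetraene, transposition of the acetate or erosion of the C2 configuration, in competition with the hydroalkoxylation; addition may also stall at one of the two hydroxyl groups. The fallback leaves palladium out and makes the same acetals by acid-catalysed acetal exchange. It sets out from 19 and returns at 21: the diol is stirred in a large excess of 3,3-dimethoxyprop-1-ene with catalytic pyridinium p-toluenesulfonate over 5 Å molecular sieves, which take up the methanol, and the mixture is quenched with Et3N. No compound outside the list is made (none, F0).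

Step 6. The ester-bearing π-allylpalladium intermediate may equilibrate between syn and anti forms and erode the 3E geometry, couple at its substituted terminus, or the base may move the skipped C3=C4/C6=C7 diene into conjugation with the ester. The fallback removes the ester before the C–C bond is made. It sets out from 10 and 11 and returns at 13: bromoester 11 is first reduced (i-Bu2AlH, CH2Cl2, −78 °C) to (2E)-4-bromo-3-methylbut-2-en-1-ol F1, and F1 is coupled with boronate 10 under the palladium catalysis of step 6. The allyl fragment then carries a hydroxymethyl group, so no acidifying carbonyl sits next to C3 and no enolate-type pathway for geometric scrambling exists; the product is alcohol 13 itself, and 12 and step 7 drop out.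

Step 10. Addition to the β,β-disubstituted dienal with a hindered 2-substituted stannane may be slow and discriminate the two carbonyl faces poorly, and the enal may isomerise during the long reaction time. The fallback sets C2 by reagent-controlled ketone reduction instead of by allyl transfer. It sets out from 14 (with 16) and returns at 17. Stannane 16 is added to 14 without chiral control (BF3·OEt2, CH2Cl2, −78 °C) to give racemic (3E,6E,8E)-1,11-bis(3-{[tert-butyl(dimethyl)silyl]oxy}prop-1-en-2-yl)-4,8-dimethylundeca-3,6,8-trien-2-ol F2. Oxidation with Dess–Martin periodinane buffered with NaHCO3 gives (3E,6E,8E)-1,11-bis(3-{[tert-butyl(dimethyl)silyl]oxy}prop-1-en-2-yl)-4,8-dimethylundeca-3,6,8-trien-2-one F3. Corey–Bakshi–Shibata reduction of F3 with (R)-2-methyl-CBS-oxazaborolidine and catecholborane in toluene at −78 °C, in which the alkenyl group acts as the large substituent, should deliver hydride to the face that gives the 2S alcohol 17.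

Further compounds
F0 | step 13 | none | none
F1 | step 6 | (2E)-4-bromo-3-methylbut-2-en-1-ol | OC/C=C(\C)CBr
F2 | step 10 | (3E,6E,8E)-1,11-bis(3-{[tert-butyl(dimethyl)silyl]oxy}prop-1-en-2-yl)-4,8-dimethylundeca-3,6,8-trien-2-ol (racemic) | OC(/C=C(\C)C/C=C/C(C)=C/CCC(=C)CO[Si](C)(C)C(C)(C)C)CC(=C)CO[Si](C)(C)C(C)(C)C
F3 | step 10 | (3E,6E,8E)-1,11-bis(3-{[tert-butyl(dimethyl)silyl]oxy}prop-1-en-2-yl)-4,8-dimethylundeca-3,6,8-trien-2-one | O=C(/C=C(\C)C/C=C/C(C)=C/CCC(=C)CO[Si](C)(C)C(C)(C)C)CC(=C)CO[Si](C)(C)C(C)(C)C
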